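Its constants are invented; no experiment stands behind them.

At 2.5 d I read the target in each flask, and what I want to know is how many doublings it has had by then.

    substrate + partner + target → 2 target (k1 = 1.1 M⁻² h⁻¹, Ea1 = 53.0 kJ mol⁻¹)
    target ⇌ isomer of the product (K2 = 4.6, k2 = 0.0029 h⁻¹, Ea2 = 122 kJ mol⁻¹, ΔH2 = −12.0 kJ mol⁻¹)
    substrate + partner → target (k3 = 0.0011 M⁻¹ h⁻¹, Ea3 = 85.0 kJ mol⁻¹)
    (constants at 90 °C)

all flasks: time 2.5 d
- amber: substrate 0.19 M (fed, over 50 h); partner 1.20 equiv; temperature 90 °C; all else is in the flask from the start; the feed brings no volume worth counting
- grey: substrate 0.19 M; partner 1.20 equiv; temperature 90 °C; everything together at the start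
- red: substrate 0.19 M; partner 1.20 equiv (fed, over 50 h); the addition at 60 °C, then warmed to 90 °C; the feed brings no volume worth counting
- teal: substrate 0.19 M; partner 1.20 equiv (fed, over 50 h); temperature 90 °C; all else is in the flask from the start; the feed brings no volume worth counting

- constants are those at 90 °C; use the activation energies and enthalpies for any other temperature

* which flask leads in amount of target, in percent of the substrate charged ("all alike" within 1.5 percentage points) (amber / grey / red / teal / all alike)
* how much target is there at the end, in percent of the substrate charged: amber
* how much target is there at the end, in percent of the substrate charged: grey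
* how much target is there at the end, in percent of the substrate charged: red
* how much target is there at the end, in percent of the substrate charged: teal

Adding the autocatalytic step and the direct step, target forms at 1.1 M⁻² h⁻¹ × [substrate][partner] × ([target] + s), where s is the direct constant over the autocatalytic one, 0.00100 M. That seed is worth 0.526% of the substrate charged. So this is autocatalysis: while the reagents stand near their charge, [target] + s grows pseudo-first-order. Its growth rate g is the autocatalytic constant times [substrate][partner] as charged, 0.0477 h⁻¹, which is a doubling every 14.5 h.

Grey grows for the whole time, so its exponent is 2.86. With the reagents held at charge and isomerisation set aside, I reckon 8.66% for target and isomer together. In amber and teal, the feed raises [substrate][partner] steadily from nothing to its charged value, which costs them half of 50 h. Their exponent is 1.67, giving 2.26% in each. So I put grey above amber and teal. Isomerisation at 0.0029 h⁻¹ is slower than g, so I read these sums as target. Red, fed at 60 °C, I leave open for now.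

The forecast names grey, with 6.7% there, 2% in amber, 2% in teal and 0.4% in red, on the ground that “feeding either reagent starves both seeding and growth”.

The simulation gives grey as the leader, with 6.78% in grey, 2.03% in amber, 2.03% in teal and 0.402% in red.

Grey's target and isomer together come to 7.15% against my 8.66%, and at 2.50 d its substrate stands at 92.9% and its partner at 94.0%. Red ends its cold feed at 2.08 d with 0.0562% of target, then has 10.0 h at 90 °C. Using g there, seed plus target is multiplied by 1.61, and taking the seed off again leaves 0.412%. Red holds 0.402% of target and 0.00632% of isomer at 2.50 d.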